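All runs come from a simulation for an exercise.

**Late target.** Target in the noon run lags and then stalls: 2% at 25.0 min, 19% at 80.0 min, still 19% at 90.0 min, while starting material falls from 34% to 31%. One run does not show that other flasks share that curve, so what follows takes it as a first guess.

| flask | starting material | partner | second reagent | temperature | remark | time |
|---|---|---|---|---|---|---|
| winter | 0.25 M | 0.50 equiv | 2.5 equiv | 0 °C | run made earlier |  |
| noon | 1 M | 0.50 equiv | 2.5 equiv | 15 °C | run made earlier |  |
| summer | 0.50 M | 0.50 equiv | 3.8 equiv | 0 °C | run made earlier |  |
| grey | 0.50 M | 0.500 equiv | 2.50 equiv | 25 °C |  | 1.0 h |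
| violet | 0.50 M | 0.500 equiv | 2.50 equiv | 5 °C |  | 1.0 h |
| red | 0.50 M | 0.500 equiv | 2.50 equiv |  | at 25 °C until 30 min, from then on at 5 °C | 1.0 h |

- winter (time / h: target / %, starting material / %): 0.833: 0, 98; 1.50: 0, 92; 3.00: 0, 78
- noon (time / min: target / %, starting material / %): 25.0: 2, 66; 50.0: 13, 49; 80.0: 19, 34; 90.0: 19, 31
- summer (time / h: target / %, starting material / %): 0.250: 4, 96; 0.667: 1, 90; 1.33: 2, 81; 3.00: 7, 70

(standard deviation of a reading: 2 percentage points)

- the best flask by amount of target, in percent of the starting material charged; "all alike" if 1.5 percentage points covers them all (grey / violet / red / all alike)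
- amount of target at the end, in percent of the starting material charged, grey
- amount of target at the end, in percent of the starting material charged, violet
- amount of target at the end, in percent of the starting material charged, red

- a reading or a percentage of target counts all its forms, free or not

**Frozen shape.** The new flasks carry 0.500 equiv of partner and 2.50 equiv of second reagent, as noon does, so a first guess freezes the shape of the noon curve and lets each flask travel along it at its own speed. Read as roughly second order (charged over left, minus one, per concentration and time), noon at 15 °C runs 3.95 times as fast as winter at 0 °C. Spread evenly over temperature, that gives a factor of 2.50 up to 25 °C and the same factor down to 5 °C. Grey then gets 74.9 min of noon-equivalent time: its time, times its concentration over noon's, times the temperature factor, a reduced time that names the minute of the noon curve where this guess places the flask.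

**First objection.** Summer was not used for the factor and has 3.8 equiv of second reagent. Its clock gives 22.8 min, near noon's first reading. Starting material reads 70% against 66%, two readings that each carry a scatter of 2 percentage points, so this comparison gives no firm objection to that clock, though second reagent differs too. Target reads 7% against 2%, but the new flasks keep noon's equivalents.

**Second objection.** The factor comes from starting material, and target may respond differently to temperature. Winter, at 0% target, cannot test this, so the doubt stays.

**Reckoning.** Between noon's readings, this estimate puts grey at 18.0%. Red gets 43.5 min and the estimate puts it at 10.1%. Violet gets 12.0 min, earlier than noon's first reading, so the estimate puts it under 2%.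

**Forecast.** The forecast gives grey as best, with grey 22%, above this reckoning, violet 2% and red 10%: “Grey should win, though the extrapolation is uncertain”.

**Result.** The best flask is grey: grey 14.4%, red 11.0%, violet 1.74%, bound forms of target counted.

    starting material + partner → intermediate (k = 0.00210 M⁻¹ s⁻¹, Ea = 72.0 kJ mol⁻¹)
    second reagent + intermediate → target (k = 4.30 × 10⁻⁴ M⁻¹ s⁻¹, Ea = 74.0 kJ mol⁻¹)
    starting material + second reagent → side product A (k = 4.60 × 10⁻⁵ M⁻¹ s⁻¹, Ea = 83.0 kJ mol⁻¹)
    starting material + target → side product B (k = 0.00370 M⁻¹ s⁻¹, Ea = 54.0 kJ mol⁻¹)
    second reagent + target ⇌ idle adduct, settled at all times (K = 0.610 M⁻¹, ΔH = −42.0 kJ mol⁻¹)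
    (constants at 25 °C)

**Hotter neighbour.** Grey's 74.9 min read 3.6 points above its flask, while red and violet fell close to their readings. The same flask as violet run at 30 °C gets 118 min of noon-equivalent time, past noon's last reading, where the curve stands at 19%. That neighbour ends with target at 15.5%, all its forms counted, and starting material at 16.3%.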